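**Assumption:** positions are given in carotenoid numbering (ring C1–C6, chain C7–C15 and C15'–C1'). In step 1 the (S,S)-configured catalyst is taken to give the (4S)-alcohol, as it does with aryl and alkenyl ketones; the (R,R) catalyst would be used if the sense proved opposite.

**Retrosynthetic overview**
1. The last C–C bond, C3'–C4', is made by a crossed aldol (Claisen–Schmidt) condensation of the C35 polyenal 26 with 3-hydroxy-3-methylbutan-2-one 27; the C2' carbinol is then set by CBS reduction of the enone, followed by global desilylation.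
2. 26 comes from the C25 aldehyde 16 by two C5 homologations (HWE with phosphonate 20, iBu2AlH, MnO2).
3. 16 comes from a Wittig reaction of the cyclohexenyl C15 phosphonium salt 12 with the C10 dialdehyde 13; 12 comes from a Stille coupling of enol triflate 7 with dienylstannane 9.
4. Ring stereocentres: C3 by asymmetric transfer hydrogenation of ketoisophorone 1; C4 by epoxidation anti to the C3 silyl ether and SmI2 opening.
5. Rings: the cyclohexene is never built, it comes intact from 1; the only ring made is the oxirane of 4 (step 3), opened again in step 4.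

Abbreviations: TBS = tert-butyldimethylsilyl, TMS = trimethylsilyl, TBSO/TMSO = the corresponding silyl ethers. From step 8 on, all operations are run under argon in dim light.

**Route**

Step 1
Reactants: 1 2,6,6-trimethylcyclohex-2-ene-1,4-dione (ketoisophorone)
Product: 2 (4S)-4-hydroxy-2,6,6-trimethylcyclohex-2-en-1-one
Conditions: RuCl[(S,S)-TsDPEN](p-cymene) (1 mol %), KOH (2 mol %), iPrOH, rt
Reagents that add atoms: none
Why: Noyori asymmetric transfer hydrogenation reduces only the unhindered carbonyl (the other is shielded by the gem-dimethyl and vinylic methyl groups), and the chiral Ru–diamine catalyst delivers hydride to one enantioface to set the future C3 centre as S.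

Step 2
Reactants: 2 (4S)-4-hydroxy-2,6,6-trimethylcyclohex-2-en-1-one
Product: 3 (4S)-4-(TBSO)-2,6,6-trimethylcyclohex-2-en-1-one
Conditions: TBSCl, imidazole, DMF, rt
Reagents that add atoms: tert-butyldimethylsilyl chloride, CC(C)(C)[Si](C)(C)Cl
Why: Imidazole-promoted silylation of the secondary allylic alcohol gives a base-stable ether whose bulk steers the next step.

Step 3
Reactants: 3 (4S)-4-(TBSO)-2,6,6-trimethylcyclohex-2-en-1-one
Product: 4 (1R,5S,6R)-5-(TBSO)-1,3,3-trimethyl-7-oxabicyclo[4.1.0]heptan-2-one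
Conditions: 30 % aq. H2O2, NaOH (0.3 equiv), MeOH, 0 °C
Reagents that add atoms: hydrogen peroxide, OO
Why: In this Weitz–Scheffer nucleophilic epoxidation the hydroperoxide adds to the enone β-carbon from the face opposite the adjacent OTBS group and the enolate closes the oxirane, so the new C4–O bond is trans to the C3–O bond by substrate control.

Step 4
Reactants: 4 (1R,5S,6R)-5-(TBSO)-1,3,3-trimethyl-7-oxabicyclo[4.1.0]heptan-2-one
Product: 5 (4S,5S)-4-(TBSO)-5-hydroxy-2,2,6-trimethylcyclohexan-1-one (both C6 epimers)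
Conditions: SmI2 (2.5 equiv), THF/MeOH, −90 °C
Reagents that add atoms: none
Why: SmI2 reductive opening of the α,β-epoxy ketone cleaves only the Cα–O bond (ketyl formation, then protonation by MeOH), so the C4–O bond and the trans-3,4 relationship are untouched; the new methyl-bearing centre is irrelevant because it becomes sp2 in step 6.

Step 5
Reactants: 5 (4S,5S)-4-(TBSO)-5-hydroxy-2,2,6-trimethylcyclohexan-1-one
Product: 6 (4S,5S)-4,5-bis(TBSO)-2,2,6-trimethylcyclohexan-1-one (both C6 epimers)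
Conditions: TBSOTf, 2,6-lutidine, CH2Cl2, −78 → 0 °C
Reagents that add atoms: tert-butyldimethylsilyl trifluoromethanesulfonate, CC(C)(C)[Si](C)(C)OS(=O)(=O)C(F)(F)F
Why: Silyl triflate silylation protects the hindered secondary alcohol quickly at low temperature, before the β-hydroxy ketone can dehydrate.

Step 6
Reactants: 6 (4S,5S)-4,5-bis(TBSO)-2,2,6-trimethylcyclohexan-1-one
Product: 7 (3S,4S)-3,4-bis(TBSO)-2,6,6-trimethylcyclohex-1-en-1-yl trifluoromethanesulfonate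
Conditions: LiN(iPr)2, THF, −78 °C; PhNTf2, −78 °C → rt
Reagents that add atoms: N-phenylbis(trifluoromethanesulfonimide), FC(F)(F)S(=O)(=O)N(c1ccccc1)S(=O)(=O)C(F)(F)F
Why: Enolate O-triflation can give only the tetrasubstituted C5=C6 enol triflate because the ketone has a single α-hydrogen, and the β-silyloxy group is too poor a leaving group to be eliminated from the enolate at −78 °C.

Step 7
Reactants: 8 (2E)-3-methylpent-2-en-4-yn-1-ol
Product: 9 (2E,4E)-3-methyl-5-(tributylstannyl)penta-2,4-dien-1-ol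
Conditions: Bu3SnH, PdCl2(PPh3)2 (2 mol %), THF, 0 °C
Reagents that add atoms: tributyltin hydride, CCCC[SnH](CCCC)CCCC
Why: Palladium-catalysed syn-hydrostannation of the terminal alkyne puts tin on the terminal carbon of the branched enyne and gives the (E)-vinylstannane without touching the existing (E)-alkene.

Step 8
Reactants: 7 (3S,4S)-3,4-bis(TBSO)-2,6,6-trimethylcyclohex-1-en-1-yl trifluoromethanesulfonate; 9 (2E,4E)-3-methyl-5-(tributylstannyl)penta-2,4-dien-1-ol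
Product: 10 (2E,4E)-5-[(3S,4S)-3,4-bis(TBSO)-2,6,6-trimethylcyclohex-1-en-1-yl]-3-methylpenta-2,4-dien-1-ol
Conditions: Pd2(dba)3 (5 mol %), AsPh3 (40 mol %), NMP, 60 °C
Reagents that add atoms: none
Why: The Stille cross-coupling joins the two sp2 carbons with retention of both alkene geometries, and AsPh3 in NMP speeds transmetalation to the hindered cyclohexenylpalladium triflate.

Step 9
Reactants: 10 (2E,4E)-5-[(3S,4S)-3,4-bis(TBSO)-2,6,6-trimethylcyclohex-1-en-1-yl]-3-methylpenta-2,4-dien-1-ol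
Product: 12 {(2E,4E)-5-[(3S,4S)-3,4-bis(TBSO)-2,6,6-trimethylcyclohex-1-en-1-yl]-3-methylpenta-2,4-dien-1-yl}triphenylphosphonium bromide, via C15 allylic bromide 11 (not isolated)
Conditions: CBr4 (1.05 equiv), PPh3 (1.1 equiv), 2,6-lutidine (0.2 equiv), CH2Cl2, 0 °C; then PPh3 (1.5 equiv), rt
Reagents that add atoms: carbon tetrabromide, BrC(Br)(Br)Br; triphenylphosphine, c1ccc(cc1)P(c1ccccc1)c1ccccc1
Why: Appel bromination under neutral conditions followed by SN2 attack of PPh3 at the primary allylic carbon gives the Wittig salt without exposing the allylic silyl ether to acid.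

Step 10
Reactants: 12 the C15 phosphonium bromide; 13 (2E,4E,6E)-2,7-dimethylocta-2,4,6-trienedial (3 equiv)
Product: 16 (3S,4S)-3,4-bis(TBSO)-12'-apo-β-caroten-12'-al, via phosphorus ylide 14 (not isolated), via 11Z isomer 15 (not isolated)
Conditions: NaOMe/MeOH added slowly to 12 and 13 in CH2Cl2, 0 °C → rt; then I2 (1 mol %), CH2Cl2/heptane, diffuse light, rt
Reagents that add atoms: none
Why: The Wittig olefination of one aldehyde of the dial (used in excess) forms C11=C12, and iodine-catalysed isomerisation converts the Z part of the mixture from the semi-stabilised ylide into the thermodynamically favoured all-E polyenal.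

Step 11
Reactants: 17 chloroacetaldehyde (50 % in water); 18 ethyl 2-(triphenyl-λ5-phosphanylidene)propanoate
Product: 19 ethyl (2E)-4-chloro-2-methylbut-2-enoate
Conditions: CH2Cl2, rt, 16 h
Reagents that add atoms: none
Why: The Wittig reaction of the stabilised α-methyl ylide is strongly E-selective and places the chlorine unambiguously at C4.

Step 12
Reactants: 19 ethyl (2E)-4-chloro-2-methylbut-2-enoate
Product: 20 ethyl (2E)-4-(diethoxyphosphoryl)-2-methylbut-2-enoate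
Conditions: P(OEt)3, NaI (5 mol %), neat, 140 °C; vacuum distillation
Reagents that add atoms: triethyl phosphite, CCOP(OCC)OCC
Why: The Michaelis–Arbuzov reaction of the primary allylic chloride is driven by loss of volatile chloroethane.

Step 13
Reactants: 16 (3S,4S)-3,4-bis(TBSO)-12'-apo-β-caroten-12'-al; 20 ethyl (2E)-4-(diethoxyphosphoryl)-2-methylbut-2-enoate
Product: 21 ethyl (3S,4S)-3,4-bis(TBSO)-8'-apo-β-caroten-8'-oate
Conditions: 20, LiN(SiMe3)2, THF, −78 °C; then 16, −78 → 0 °C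
Reagents that add atoms: none
Why: Horner–Wadsworth–Emmons olefination of the vinylogous phosphonoacetate anion at its phosphorus-bearing carbon forms the new E double bond C11'=C12' and adds five carbons.

Step 14
Reactants: 21 ethyl (3S,4S)-3,4-bis(TBSO)-8'-apo-β-caroten-8'-oate
Product: 22 (3S,4S)-3,4-bis(TBSO)-8'-apo-β-caroten-8'-ol
Conditions: iBu2AlH (2.5 equiv), CH2Cl2, −78 °C; aq. KNaC4H4O6 work-up
Reagents that add atoms: none
Why: The aluminium hydride reduces the conjugated ester to the allylic alcohol at low temperature without touching the polyene or the silyl ethers.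

Step 15
Reactants: 22 (3S,4S)-3,4-bis(TBSO)-8'-apo-β-caroten-8'-ol
Product: 23 (3S,4S)-3,4-bis(TBSO)-8'-apo-β-caroten-8'-al
Conditions: activated MnO2 (20 equiv), CH2Cl2, rt
Reagents that add atoms: none
Why: MnO2 oxidises the allylic alcohol selectively to the conjugated aldehyde under neutral conditions.

Step 16
Reactants: 23 (3S,4S)-3,4-bis(TBSO)-8'-apo-β-caroten-8'-al; 20 ethyl (2E)-4-(diethoxyphosphoryl)-2-methylbut-2-enoate
Product: 24 ethyl (3S,4S)-3,4-bis(TBSO)-4'-apo-β-caroten-4'-oate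
Conditions: 20, LiN(SiMe3)2, THF, −78 °C; then 23, −78 → 0 °C
Reagents that add atoms: none
Why: A second Horner–Wadsworth–Emmons olefination with the same reagent forms the E double bond C7'=C8' and brings the chain to C35.

Step 17
Reactants: 24 ethyl (3S,4S)-3,4-bis(TBSO)-4'-apo-β-caroten-4'-oate
Product: 25 (3S,4S)-3,4-bis(TBSO)-4'-apo-β-caroten-4'-ol
Conditions: iBu2AlH (2.5 equiv), CH2Cl2, −78 °C; aq. KNaC4H4O6 work-up
Reagents that add atoms: none
Why: Ester-to-allylic-alcohol reduction as in step 14.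

Step 18
Reactants: 25 (3S,4S)-3,4-bis(TBSO)-4'-apo-β-caroten-4'-ol
Product: 26 (3S,4S)-3,4-bis(TBSO)-4'-apo-β-caroten-4'-al
Conditions: activated MnO2 (20 equiv), CH2Cl2, rt
Reagents that add atoms: none
Why: Allylic oxidation as in step 15 gives the non-enolisable α-methyl polyenal needed for the aldol.

Step 19
Reactants: 26 (3S,4S)-3,4-bis(TBSO)-4'-apo-β-caroten-4'-al; 27 3-hydroxy-3-methylbutan-2-one (10 equiv)
Product: 29 (3S,4S)-3,4-bis(TBSO)-1'-hydroxy-3',4'-didehydro-1',2'-dihydro-β,ψ-caroten-2'-one, via aldol adduct 28 (not isolated)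
Conditions: KOH (3 equiv), MeOH/THF 1:1, rt, 16 h
Reagents that add atoms: none
Why: In this Claisen–Schmidt aldol condensation the ketone can enolise only at its methyl group and the aldehyde has no α-hydrogen, so the crossed aldol addition at C4' followed by E1cB loss of water from 28 gives the (E)-enone and joins C3' to C4'.

Step 20
Reactants: 29 the C40 α'-hydroxy enone
Product: 30 (3S,4S)-3,4-bis(TBSO)-1'-(TMSO)-3',4'-didehydro-1',2'-dihydro-β,ψ-caroten-2'-one
Conditions: N-(trimethylsilyl)imidazole (5 equiv), CH2Cl2, rt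
Reagents that add atoms: N-(trimethylsilyl)imidazole, C[Si](C)(C)n1ccnc1
Why: Neutral silyl transfer masks the tertiary hydroxyl, which would otherwise consume borane, and makes the C1' side of the ketone unambiguously the bulky one.

Step 21
Reactants: 30 the C40 enone 1'-TMS ether
Product: 31 (3S,4S,2'S)-3,4-bis(TBSO)-1'-(TMSO)-3',4'-didehydro-1',2'-dihydro-β,ψ-caroten-2'-ol
Conditions: (R)-2-methyl-CBS-oxazaborolidine (1.0 equiv), catecholborane (3 equiv), toluene/CH2Cl2, −78 °C; MeOH quench, pH 7 buffer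
Reagents that add atoms: none
Why: In the Corey–Bakshi–Shibata reduction the ketone binds the catalyst boron anti to the bulky CMe2(OTMS) group and the coordinated borane delivers hydride to the Re face, giving the (2'S) allylic alcohol by 1,2-reduction.

Step 22
Reactants: 31 the tris-silyl ether
Product: 32 (3S,4S,2'S)-3',4'-didehydro-1',2'-dihydro-β,ψ-carotene-3,4,1',2'-tetrol (CNP0343898.2)
Conditions: Bu4NF (8 equiv), AcOH (4 equiv), THF, rt → 40 °C
Reagents that add atoms: none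
Why: Fluoride-mediated desilylation, buffered with acetic acid, removes all three silyl ethers under near-neutral conditions that the allylic polyene alcohols tolerate.

**Compound list**

1 | 2,6,6-trimethylcyclohex-2-ene-1,4-dione (ketoisophorone) | CC1=CC(=O)CC(C)(C)C1=O | starting material
2 | (4S)-4-hydroxy-2,6,6-trimethylcyclohex-2-en-1-one | CC1=C[C@@H](O)CC(C)(C)C1=O | intermediate
3 | (4S)-4-[(tert-butyldimethylsilyl)oxy]-2,6,6-trimethylcyclohex-2-en-1-one | CC1=C[C@@H](O[Si](C)(C)C(C)(C)C)CC(C)(C)C1=O | intermediate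
4 | (1R,5S,6R)-5-[(tert-butyldimethylsilyl)oxy]-1,3,3-trimethyl-7-oxabicyclo[4.1.0]heptan-2-one | C[C@@]12O[C@@H]1[C@@H](O[Si](C)(C)C(C)(C)C)CC(C)(C)C2=O | intermediate
5 | (4S,5S)-4-[(tert-butyldimethylsilyl)oxy]-5-hydroxy-2,2,6-trimethylcyclohexan-1-one, C6 epimers | CC1[C@H](O)[C@@H](O[Si](C)(C)C(C)(C)C)CC(C)(C)C1=O | intermediate
6 | (4S,5S)-4,5-bis[(tert-butyldimethylsilyl)oxy]-2,2,6-trimethylcyclohexan-1-one, C6 epimers | CC1[C@H](O[Si](C)(C)C(C)(C)C)[C@@H](O[Si](C)(C)C(C)(C)C)CC(C)(C)C1=O | intermediate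
7 | (3S,4S)-3,4-bis[(tert-butyldimethylsilyl)oxy]-2,6,6-trimethylcyclohex-1-en-1-yl trifluoromethanesulfonate | CC1=C(OS(=O)(=O)C(F)(F)F)C(C)(C)C[C@H](O[Si](C)(C)C(C)(C)C)[C@H]1O[Si](C)(C)C(C)(C)C | intermediate
8 | (2E)-3-methylpent-2-en-4-yn-1-ol | C#C/C(C)=C/CO | starting material
9 | (2E,4E)-3-methyl-5-(tributylstannyl)penta-2,4-dien-1-ol | CCCC[Sn](CCCC)(CCCC)/C=C/C(C)=C/CO | intermediate
10 | (2E,4E)-5-[(3S,4S)-3,4-bis(TBSO)-2,6,6-trimethylcyclohex-1-en-1-yl]-3-methylpenta-2,4-dien-1-ol | CC1=C(/C=C/C(C)=C/CO)C(C)(C)C[C@H](O[Si](C)(C)C(C)(C)C)[C@H]1O[Si](C)(C)C(C)(C)C | intermediate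
11 | (2E,4E)-5-[(3S,4S)-3,4-bis(TBSO)-2,6,6-trimethylcyclohex-1-en-1-yl]-3-methylpenta-2,4-dien-1-yl bromide (not isolated) | CC1=C(/C=C/C(C)=C/CBr)C(C)(C)C[C@H](O[Si](C)(C)C(C)(C)C)[C@H]1O[Si](C)(C)C(C)(C)C | intermediate
12 | {(2E,4E)-5-[(3S,4S)-3,4-bis(TBSO)-2,6,6-trimethylcyclohex-1-en-1-yl]-3-methylpenta-2,4-dien-1-yl}triphenylphosphonium bromide | CC1=C(/C=C/C(C)=C/C[P+](c2ccccc2)(c2ccccc2)c2ccccc2)C(C)(C)C[C@H](O[Si](C)(C)C(C)(C)C)[C@H]1O[Si](C)(C)C(C)(C)C.[Br-] | intermediate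
13 | (2E,4E,6E)-2,7-dimethylocta-2,4,6-trienedial | O=C/C(C)=C/C=C/C=C(C)/C=O | starting material
14 | ylide of 12, {(2E,4E)-5-[(3S,4S)-3,4-bis(TBSO)-2,6,6-trimethylcyclohex-1-en-1-yl]-3-methylpenta-2,4-dien-1-ylidene}triphenyl-λ5-phosphane (not isolated) | CC1=C(/C=C/C(C)=C/C=P(c2ccccc2)(c2ccccc2)c2ccccc2)C(C)(C)C[C@H](O[Si](C)(C)C(C)(C)C)[C@H]1O[Si](C)(C)C(C)(C)C | intermediate
15 | (11Z)-isomer of 16, (3S,4S,11Z)-3,4-bis(TBSO)-12'-apo-β-caroten-12'-al (not isolated) | CC1=C(/C=C/C(C)=C/C=C\C(C)=C\C=C\C=C(C)\C=O)C(C)(C)C[C@H](O[Si](C)(C)C(C)(C)C)[C@H]1O[Si](C)(C)C(C)(C)C | intermediate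
16 | (3S,4S)-3,4-bis(TBSO)-12'-apo-β-caroten-12'-al, i.e. (2E,4E,6E,8E,10E,12E)-13-[(3S,4S)-3,4-bis(TBSO)-2,6,6-trimethylcyclohex-1-en-1-yl]-2,7,11-trimethyltrideca-2,4,6,8,10,12-hexaenal | CC1=C(/C=C/C(C)=C/C=C/C(C)=C/C=C/C=C(C)/C=O)C(C)(C)C[C@H](O[Si](C)(C)C(C)(C)C)[C@H]1O[Si](C)(C)C(C)(C)C | intermediate
17 | chloroacetaldehyde | ClCC=O | starting material
18 | ethyl 2-(triphenyl-λ5-phosphanylidene)propanoate | CCOC(=O)C(C)=P(c1ccccc1)(c1ccccc1)c1ccccc1 | starting material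
19 | ethyl (2E)-4-chloro-2-methylbut-2-enoate | CCOC(=O)/C(C)=C/CCl | intermediate
20 | ethyl (2E)-4-(diethoxyphosphoryl)-2-methylbut-2-enoate | CCOC(=O)/C(C)=C/CP(=O)(OCC)OCC | intermediate
21 | ethyl (3S,4S)-3,4-bis(TBSO)-8'-apo-β-caroten-8'-oate (all-E) | CC1=C(/C=C/C(C)=C/C=C/C(C)=C/C=C/C=C(C)/C=C/C=C(C)/C(=O)OCC)C(C)(C)C[C@H](O[Si](C)(C)C(C)(C)C)[C@H]1O[Si](C)(C)C(C)(C)C | intermediate
22 | (3S,4S)-3,4-bis(TBSO)-8'-apo-β-caroten-8'-ol | CC1=C(/C=C/C(C)=C/C=C/C(C)=C/C=C/C=C(C)/C=C/C=C(C)/CO)C(C)(C)C[C@H](O[Si](C)(C)C(C)(C)C)[C@H]1O[Si](C)(C)C(C)(C)C | intermediate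
23 | (3S,4S)-3,4-bis(TBSO)-8'-apo-β-caroten-8'-al | CC1=C(/C=C/C(C)=C/C=C/C(C)=C/C=C/C=C(C)/C=C/C=C(C)/C=O)C(C)(C)C[C@H](O[Si](C)(C)C(C)(C)C)[C@H]1O[Si](C)(C)C(C)(C)C | intermediate
24 | ethyl (3S,4S)-3,4-bis(TBSO)-4'-apo-β-caroten-4'-oate (all-E) | CC1=C(/C=C/C(C)=C/C=C/C(C)=C/C=C/C=C(C)/C=C/C=C(C)/C=C/C=C(C)/C(=O)OCC)C(C)(C)C[C@H](O[Si](C)(C)C(C)(C)C)[C@H]1O[Si](C)(C)C(C)(C)C | intermediate
25 | (3S,4S)-3,4-bis(TBSO)-4'-apo-β-caroten-4'-ol | CC1=C(/C=C/C(C)=C/C=C/C(C)=C/C=C/C=C(C)/C=C/C=C(C)/C=C/C=C(C)/CO)C(C)(C)C[C@H](O[Si](C)(C)C(C)(C)C)[C@H]1O[Si](C)(C)C(C)(C)C | intermediate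
26 | (3S,4S)-3,4-bis(TBSO)-4'-apo-β-caroten-4'-al | CC1=C(/C=C/C(C)=C/C=C/C(C)=C/C=C/C=C(C)/C=C/C=C(C)/C=C/C=C(C)/C=O)C(C)(C)C[C@H](O[Si](C)(C)C(C)(C)C)[C@H]1O[Si](C)(C)C(C)(C)C | intermediate
27 | 3-hydroxy-3-methylbutan-2-one | CC(=O)C(C)(C)O | starting material
28 | (3S,4S)-3,4-bis(TBSO)-1',4'-dihydroxy-1',2'-dihydro-β,ψ-caroten-2'-one, C4' epimers (not isolated) | CC1=C(/C=C/C(C)=C/C=C/C(C)=C/C=C/C=C(C)/C=C/C=C(C)/C=C/C=C(C)/C(O)CC(=O)C(C)(C)O)C(C)(C)C[C@H](O[Si](C)(C)C(C)(C)C)[C@H]1O[Si](C)(C)C(C)(C)C | intermediate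
29 | (3S,4S)-3,4-bis(TBSO)-1'-hydroxy-3',4'-didehydro-1',2'-dihydro-β,ψ-caroten-2'-one | CC1=C(/C=C/C(C)=C/C=C/C(C)=C/C=C/C=C(C)/C=C/C=C(C)/C=C/C=C(C)/C=C/C(=O)C(C)(C)O)C(C)(C)C[C@H](O[Si](C)(C)C(C)(C)C)[C@H]1O[Si](C)(C)C(C)(C)C | intermediate
30 | (3S,4S)-3,4-bis(TBSO)-1'-(TMSO)-3',4'-didehydro-1',2'-dihydro-β,ψ-caroten-2'-one | CC1=C(/C=C/C(C)=C/C=C/C(C)=C/C=C/C=C(C)/C=C/C=C(C)/C=C/C=C(C)/C=C/C(=O)C(C)(C)O[Si](C)(C)C)C(C)(C)C[C@H](O[Si](C)(C)C(C)(C)C)[C@H]1O[Si](C)(C)C(C)(C)C | intermediate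
31 | (3S,4S,2'S)-3,4-bis(TBSO)-1'-(TMSO)-3',4'-didehydro-1',2'-dihydro-β,ψ-caroten-2'-ol | CC1=C(/C=C/C(C)=C/C=C/C(C)=C/C=C/C=C(C)/C=C/C=C(C)/C=C/C=C(C)/C=C/[C@H](O)C(C)(C)O[Si](C)(C)C)C(C)(C)C[C@H](O[Si](C)(C)C(C)(C)C)[C@H]1O[Si](C)(C)C(C)(C)C | intermediate
32 | (3S,4S,2'S)-3',4'-didehydro-1',2'-dihydro-β,ψ-carotene-3,4,1',2'-tetrol | CC1=C(/C=C/C(C)=C/C=C/C(C)=C/C=C/C=C(C)/C=C/C=C(C)/C=C/C=C(C)/C=C/[C@H](O)C(C)(C)O)C(C)(C)C[C@H](O)[C@H]1O | target

**Step count**
Total: 22 steps. Longest linear sequence: 19 steps (1 → 32 through steps 1–6, 8–10 and 13–22).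

**Three steps most likely to fail, with fallbacks**

Step 21 (CBS reduction). Both the sense and the level of induction rest on the CMe2(OTMS) group acting as the large substituent against an (E)-alkenyl group, for which there is no direct precedent. A ketone conjugated to eleven double bonds may also react slowly. The configuration of 31 must therefore be checked (Mosher esters, chiral HPLC). The fallback replaces asymmetric reduction by resolution and sets out from 29. Luche reduction (NaBH4, CeCl3·7H2O, MeOH/THF, −40 °C) gives the 2'-epimeric diol (3S,4S,2'RS)-3,4-bis(TBSO)-3',4'-didehydro-1',2'-dihydro-β,ψ-carotene-1',2'-diol F1. Acylation of its secondary hydroxyl with (1S)-(−)-camphanic chloride (pyridine, DMAP, CH2Cl2) and preparative HPLC of the two diastereomeric esters gives the (2'S)-2'-O-[(1S,4R)-camphanoyl] ester F2. Methanolysis (K2CO3, MeOH/THF, rt) gives the (3S,4S,2'S)-3,4-bis(TBSO)-1',2'-diol F3, and Bu4NF in THF then gives 32, where the fallback rejoins the route.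

Step 8 (Stille coupling). The triflate carbon is flanked by a quaternary carbon and a methyl-bearing sp2 carbon, so transmetalation may stall and the stannane may homocouple or protodestannylate. The fallback builds the side chain by Heck reaction and chain extension and sets out from 7. Heck reaction with but-3-en-2-one (Pd(OAc)2, PPh3, Et3N, DMF, 70 °C) gives the β-ionone analogue (3E)-4-[(3S,4S)-3,4-bis(TBSO)-2,6,6-trimethylcyclohex-1-en-1-yl]but-3-en-2-one F4. HWE reaction with triethyl phosphonoacetate (NaH, THF, rt; the minor 2Z isomer is removed by chromatography) gives ethyl (2E,4E)-5-[(3S,4S)-3,4-bis(TBSO)-2,6,6-trimethylcyclohex-1-en-1-yl]-3-methylpenta-2,4-dienoate F5. Reduction with iBu2AlH (CH2Cl2, −78 °C) gives 10, where the fallback rejoins the route.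

Step 19 (aldol condensation on the C35 polyenal). Hydroxide-mediated condensation may be slow on the poorly soluble, vinylogously deactivated aldehyde, and long exposure to base can degrade the polyene. The fallback keeps the same C3'–C4' bond but makes it by a directed aldol addition with separate dehydration, and sets out from 27 and 26. Silylation of 27 (TMSCl, imidazole, DMF, rt) gives 3-methyl-3-[(trimethylsilyl)oxy]butan-2-one F6. Its kinetic lithium enolate (LiN(iPr)2, THF, −78 °C) adds to 26 to give the β-hydroxy ketone (3S,4S)-3,4-bis(TBSO)-4'-hydroxy-1'-(TMSO)-1',2'-dihydro-β,ψ-caroten-2'-one F7. Mesylation with in-situ E1cB elimination (MsCl, excess Et3N, CH2Cl2, 0 °C → rt) gives 30, where the fallback rejoins the route.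

**Further compounds**

F1 | step 21 | (3S,4S,2'RS)-3,4-bis(TBSO)-3',4'-didehydro-1',2'-dihydro-β,ψ-carotene-1',2'-diol | CC1=C(/C=C/C(C)=C/C=C/C(C)=C/C=C/C=C(C)/C=C/C=C(C)/C=C/C=C(C)/C=C/C(O)C(C)(C)O)C(C)(C)C[C@H](O[Si](C)(C)C(C)(C)C)[C@H]1O[Si](C)(C)C(C)(C)C
F2 | step 21 | (3S,4S,2'S)-3,4-bis(TBSO)-1'-hydroxy-3',4'-didehydro-1',2'-dihydro-β,ψ-caroten-2'-yl (1S,4R)-camphanate | CC1=C(/C=C/C(C)=C/C=C/C(C)=C/C=C/C=C(C)/C=C/C=C(C)/C=C/C=C(C)/C=C/[C@H](OC(=O)[C@@]23CC[C@@](C)(C(=O)O2)C3(C)C)C(C)(C)O)C(C)(C)C[C@H](O[Si](C)(C)C(C)(C)C)[C@H]1O[Si](C)(C)C(C)(C)C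
F3 | step 21 | (3S,4S,2'S)-3,4-bis(TBSO)-3',4'-didehydro-1',2'-dihydro-β,ψ-carotene-1',2'-diol | CC1=C(/C=C/C(C)=C/C=C/C(C)=C/C=C/C=C(C)/C=C/C=C(C)/C=C/C=C(C)/C=C/[C@H](O)C(C)(C)O)C(C)(C)C[C@H](O[Si](C)(C)C(C)(C)C)[C@H]1O[Si](C)(C)C(C)(C)C
F4 | step 8 | (3E)-4-[(3S,4S)-3,4-bis(TBSO)-2,6,6-trimethylcyclohex-1-en-1-yl]but-3-en-2-one | CC1=C(/C=C/C(C)=O)C(C)(C)C[C@H](O[Si](C)(C)C(C)(C)C)[C@H]1O[Si](C)(C)C(C)(C)C
F5 | step 8 | ethyl (2E,4E)-5-[(3S,4S)-3,4-bis(TBSO)-2,6,6-trimethylcyclohex-1-en-1-yl]-3-methylpenta-2,4-dienoate | CC1=C(/C=C/C(C)=C/C(=O)OCC)C(C)(C)C[C@H](O[Si](C)(C)C(C)(C)C)[C@H]1O[Si](C)(C)C(C)(C)C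
F6 | step 19 | 3-methyl-3-[(trimethylsilyl)oxy]butan-2-one | CC(=O)C(C)(C)O[Si](C)(C)C
F7 | step 19 | (3S,4S)-3,4-bis(TBSO)-4'-hydroxy-1'-(TMSO)-1',2'-dihydro-β,ψ-caroten-2'-one, C4' epimers | CC1=C(/C=C/C(C)=C/C=C/C(C)=C/C=C/C=C(C)/C=C/C=C(C)/C=C/C=C(C)/C(O)CC(=O)C(C)(C)O[Si](C)(C)C)C(C)(C)C[C@H](O[Si](C)(C)C(C)(C)C)[C@H]1O[Si](C)(C)C(C)(C)C
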